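A direct plan would add the aryllithium from 1-(benzyloxy)-4-bromo-8-methoxynaphthalene A1 to 7-methoxyphthalide A2, dehydrate the keto alcohol to an isobenzofuran, trap it with a vinyl sulfoxide and eliminate to the racemic 1-aryl-1,4-epoxy-1,4-dihydronaphthalene A3, hydrogenate and hydrogenolyse this to the racemic cis-alcohol A4, and resolve A4 with a lipase.
Its three weakest points would be these.
- The closing enzymatic kinetic resolution would be the only source of absolute configuration and would discard at least half of the most advanced material.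
- The one-pot hydrogenation and benzylic C–O hydrogenolysis would leave the cis relation to the unsecured stereochemical course of cleaving a tertiary diaryl C–O bond on palladium, with the second benzylic C–O bond and the new carbinol open to over-reduction.
- The isobenzofuran formation, cycloaddition and sulfoxide elimination cascade would pass through a labile diene and need an acetylene surrogate, only to build a racemic oxygen bridge that is then taken apart; together with protection and phthalide making, most steps would add no stereochemical information.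

**Plan of the new route**
- Cuts, in retrosynthetic order: C1–H (ketone reduction), C1–C8a (anionic acylation of an aryl bromide), C4–C4a with O–C2 re-formed (retro-Claisen), C2–O (carbinol from a 2-oxo ester), C3=C4 (olefination of a naphthaldehyde).
- Enabling feature: the methoxy oxygen on C5 of the anisole ring is ortho to C4a, and C4a carries the methine C4 followed by C3 and C2. The array O–C5–C4a–C4–C3–C2 is the imprint of an aromatic Claisen rearrangement of an aryl 3-naphthylallyl ether.
- The rearrangement makes the hindered diarylmethine C4 intramolecularly, with chirality transferred from a catalytically set 2-hydroxy ester, and puts the C5 oxygen in place. Symmetrical 3,5-dibromophenol leaves no regiochemical choice.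
- Order of rings: the bought naphthalene first carries the whole C1–C4 chain, the anisole ring is attached second, and ring B closes last by C1–C8a acylation (C1–C2 and C3–C4 already exist), the spare bromine leaving in the same flask.
- C1 is set by catalyst-controlled transfer hydrogenation, so no resolution, no C–O hydrogenolysis, no isobenzofuran and no racemic or oxygen-bridged tetracycle occurs.

Key step: step 7

Assumption: in step 5 the (S)-configured diphosphine is taken to give the (2S)-hydroxy ester, as (S)-biaryl diphosphine–ruthenium catalysts do with simple 2-oxo esters; were the sense opposite, the antipodal ligand would be used and nothing else would change.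

Step 1
Reactants: 1 8-methoxynaphthalen-1-ol
Product: 2 4-bromo-8-methoxynaphthalen-1-ol
Conditions: NBS (1.0 equiv), MeCN, −20 to 0 °C
Reagents that add atoms: N-bromosuccinimide, O=C1CCC(=O)N1Br
Why: Electrophilic aromatic bromination; the hydrogen-bonded naphthol OH is the strongest donor, so bromine should enter para to it (C4) and not the methoxy-bearing ring.

Step 2
Reactants: 2 4-bromo-8-methoxynaphthalen-1-ol
Product: 3 1-bromo-5-methoxy-4-(methoxymethoxy)naphthalene
Conditions: NaH, THF–DMF, 0 °C; MOMCl, 0 °C to rt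
Reagents that add atoms: chloromethyl methyl ether, COCCl
Why: Williamson-type O-alkylation of the naphthoxide; the acetal ether should tolerate organolithiums, 180 °C and base, and is shed by acid in the work-up of step 10.

Step 3
Reactants: 3 1-bromo-5-methoxy-4-(methoxymethoxy)naphthalene
Product: 5 5-methoxy-4-(methoxymethoxy)naphthalene-1-carbaldehyde, via aryllithium 4 (not isolated)
Conditions: n-BuLi (1.05 equiv), THF, −78 °C; DMF, −78 to 0 °C; aq. NH4Cl
Reagents that add atoms: N,N-dimethylformamide, CN(C)C=O
Why: Bromine–lithium exchange followed by Bouveault formylation, which places the future C4 carbon on the naphthalene.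

Step 4
Reactants: 5 5-methoxy-4-(methoxymethoxy)naphthalene-1-carbaldehyde; 6 ethyl 2-oxo-3-(triphenyl-λ5-phosphanylidene)propanoate
Product: 7 ethyl (3E)-4-[5-methoxy-4-(methoxymethoxy)naphthalen-1-yl]-2-oxobut-3-enoate
Conditions: toluene, 90 °C
Reagents that add atoms: none
Why: Wittig olefination with a stabilised acyl ylide, which should give the (E)-enone and brings in C3, C2 and C1 at once.

Step 5
Reactants: 7 ethyl (3E)-4-[5-methoxy-4-(methoxymethoxy)naphthalen-1-yl]-2-oxobut-3-enoate
Product: 8 ethyl (2S,3E)-2-hydroxy-4-[5-methoxy-4-(methoxymethoxy)naphthalen-1-yl]but-3-enoate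
Conditions: [RuCl(p-cymene)((S)-SEGPHOS)]Cl (1 mol %), H2 (20 atm), EtOH–CH2Cl2, 30 °C, stopped after 1 equiv H2
Reagents that add atoms: none
Why: Noyori-type asymmetric hydrogenation of the activated 2-oxo ester carbonyl by a divalent ruthenium–diphosphine catalyst, which sets C2 as (S) by ester-chelated hydride delivery and at low temperature should leave the alkene untouched.

Step 6
Reactants: 8 ethyl (2S,3E)-2-hydroxy-4-[5-methoxy-4-(methoxymethoxy)naphthalen-1-yl]but-3-enoate; 9 3,5-dibromophenol
Product: 10 ethyl (2R,3E)-2-(3,5-dibromophenoxy)-4-[5-methoxy-4-(methoxymethoxy)naphthalen-1-yl]but-3-enoate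
Conditions: PPh3, DIAD, toluene, 0 °C to rt
Reagents that add atoms: none
Why: Mitsunobu etherification; the acidic phenol should displace the activated 2-hydroxy ester by SN2 (favoured next to the ester carbonyl) with inversion, turning (2S) into (2R).

Step 7
Reactants: 10 ethyl (2R,3E)-2-(3,5-dibromophenoxy)-4-[5-methoxy-4-(methoxymethoxy)naphthalen-1-yl]but-3-enoate
Product: 12 ethyl (2E,4S)-4-[2-(acetyloxy)-4,6-dibromophenyl]-4-[5-methoxy-4-(methoxymethoxy)naphthalen-1-yl]but-2-enoate, via phenol 11 (not isolated)
Conditions: Ac2O (5 equiv), N,N-diethylaniline, 180 °C, sealed vessel, Ar; chromatography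
Reagents that add atoms: acetic anhydride, CC(=O)OC(C)=O
Why: Thermal aromatic Claisen rearrangement: a concerted suprafacial [3,3] shift breaks O–C2 while C4 bonds to an ortho carbon of the dibromophenoxy ring, the dienone tautomerises to phenol 11, and acetic anhydride acetylates it at once so that neither oxa-Michael closure onto the new enoate nor an abnormal Claisen reaction can follow. The closest known reaction type is the rearrangement of enantioenriched secondary allyl aryl ethers with 1,3-transfer of chirality; no ring is closed, only the chair-like six-membered transition state is cyclic. The new stereocentre C4 is controlled by C2: with the ester group pseudo-equatorial and the naphthyl group of the (E)-alkene equatorial, the aryl carbon arrives on the alkene face from which the oxygen leaves, which turns (2R) into (4S) and gives the (2E)-enoate. Regioselectivity needs no control because the two ortho carbons of the 3,5-dibromophenyl ether are equivalent, and each is flanked by a bromine that later serves the ring closure. Fidelity requires the concerted path to outrun ionisation to a phenoxide and allyl cation pair, which the weakly polar amine medium, the absence of a Lewis acid and the electron-withdrawing ester at C2 should favour. Any (2Z)-enoate, which would carry the opposite C4 configuration, is removed by chromatography.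

Step 8
Reactants: 12 ethyl (2E,4S)-4-[2-(acetyloxy)-4,6-dibromophenyl]-4-[5-methoxy-4-(methoxymethoxy)naphthalen-1-yl]but-2-enoate
Product: 13 ethyl (4S)-4-[2-(acetyloxy)-4,6-dibromophenyl]-4-[5-methoxy-4-(methoxymethoxy)naphthalen-1-yl]butanoate
Conditions: Cu(OAc)2·H2O (5 mol %), 1,2-bis(diphenylphosphino)benzene (5 mol %), (EtO)2MeSiH (2 equiv), t-BuOH (2 equiv), toluene, rt
Reagents that add atoms: none
Why: Copper hydride conjugate reduction (Stryker-type); hydride goes to C3 of the enoate only, so the aryl bromides, the aryl acetate and the C4 stereocentre (no allyl-metal intermediate) should stay untouched.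

Step 9
Reactants: 13 ethyl (4S)-4-[2-(acetyloxy)-4,6-dibromophenyl]-4-[5-methoxy-4-(methoxymethoxy)naphthalen-1-yl]butanoate
Product: 16 (4S)-4-(2,4-dibromo-6-methoxyphenyl)-4-[5-methoxy-4-(methoxymethoxy)naphthalen-1-yl]butanoic acid, via phenol 14 (not isolated), via methyl ether ester 15 (not isolated)
Conditions: K2CO3, MeI, EtOH, 40 °C; then 2 M NaOH, 50 °C; 1 M HCl to pH 3, 0 °C
Reagents that add atoms: iodomethane, CI; sodium hydroxide, [Na+].[OH-]
Why: Ethanolysis of the aryl acetate, Williamson O-methylation of the phenoxide (now free of any Michael acceptor) and saponification in one flask should give the acid for ring closure with the C5 methoxy group in place.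

Step 10
Reactants: 16 (4S)-4-(2,4-dibromo-6-methoxyphenyl)-4-[5-methoxy-4-(methoxymethoxy)naphthalen-1-yl]butanoic acid
Product: 20 (4S)-4-(4-hydroxy-5-methoxynaphthalen-1-yl)-5-methoxy-3,4-dihydronaphthalen-1(2H)-one, via trilithio carboxylate 17 (not isolated), via gem-diolate 18 (not isolated), via MOM ketone 19 (not isolated)
Conditions: t-BuLi (5.2 equiv), THF, −78 to −20 °C; then MeOH, 3 M HCl, 45 °C
Reagents that add atoms: none
Why: Parham cyclization; bromine–lithium exchange at both bromides, acylation of the C8a aryllithium by the lithium carboxylate to a gem-diolate that cannot over-add, protonation of the C7 aryllithium and acid cleavage of the acetal ether should give the tetralone acylated only at C8a, a site no Friedel–Crafts reaction would choose over the naphthalene.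

Step 11
Reactants: 20 (4S)-4-(4-hydroxy-5-methoxynaphthalen-1-yl)-5-methoxy-3,4-dihydronaphthalen-1(2H)-one
Product: 21 (1S,4S)-4-(4-hydroxy-5-methoxynaphthalen-1-yl)-5-methoxy-1,2,3,4-tetrahydronaphthalen-1-ol
Conditions: RuCl[(S,S)-TsDPEN](p-cymene) (1 mol %), HCO2H–Et3N (5:2), EtOAc, 30 °C
Reagents that add atoms: none
Why: Noyori–Ikariya asymmetric transfer hydrogenation; the (S,S)-catalyst should give the (1S)-carbinol as it does with 1-tetralone, and the face it attacks is also the one anti to the pseudo-axial C4 naphthyl group, so catalyst and substrate are matched for the cis (1S,4S) alcohol.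

**Compound list**

1 | 8-methoxynaphthalen-1-ol | COc1cccc2cccc(O)c12 | starting material
2 | 4-bromo-8-methoxynaphthalen-1-ol | COc1cccc2c(Br)ccc(O)c12 | intermediate
3 | 1-bromo-5-methoxy-4-(methoxymethoxy)naphthalene | COCOc1ccc(Br)c2cccc(OC)c12 | intermediate
4 | [5-methoxy-4-(methoxymethoxy)naphthalen-1-yl]lithium | [Li]c1ccc(OCOC)c2c(OC)cccc12 | intermediate (not isolated)
5 | 5-methoxy-4-(methoxymethoxy)naphthalene-1-carbaldehyde | O=Cc1ccc(OCOC)c2c(OC)cccc12 | intermediate
6 | ethyl 2-oxo-3-(triphenyl-λ5-phosphanylidene)propanoate | CCOC(=O)C(=O)C=P(c1ccccc1)(c1ccccc1)c1ccccc1 | starting material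
7 | ethyl (3E)-4-[5-methoxy-4-(methoxymethoxy)naphthalen-1-yl]-2-oxobut-3-enoate | CCOC(=O)C(=O)/C=C/c1ccc(OCOC)c2c(OC)cccc12 | intermediate
8 | ethyl (2S,3E)-2-hydroxy-4-[5-methoxy-4-(methoxymethoxy)naphthalen-1-yl]but-3-enoate | CCOC(=O)[C@@H](O)/C=C/c1ccc(OCOC)c2c(OC)cccc12 | intermediate
9 | 3,5-dibromophenol | Oc1cc(Br)cc(Br)c1 | starting material
10 | ethyl (2R,3E)-2-(3,5-dibromophenoxy)-4-[5-methoxy-4-(methoxymethoxy)naphthalen-1-yl]but-3-enoate | CCOC(=O)[C@H](Oc1cc(Br)cc(Br)c1)/C=C/c1ccc(OCOC)c2c(OC)cccc12 | intermediate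
11 | ethyl (2E,4S)-4-(2,4-dibromo-6-hydroxyphenyl)-4-[5-methoxy-4-(methoxymethoxy)naphthalen-1-yl]but-2-enoate | Oc1cc(Br)cc(Br)c1[C@H](c1ccc(OCOC)c2c(OC)cccc12)/C=C/C(=O)OCC | intermediate (not isolated)
12 | ethyl (2E,4S)-4-[2-(acetyloxy)-4,6-dibromophenyl]-4-[5-methoxy-4-(methoxymethoxy)naphthalen-1-yl]but-2-enoate | CC(=O)Oc1cc(Br)cc(Br)c1[C@H](c1ccc(OCOC)c2c(OC)cccc12)/C=C/C(=O)OCC | intermediate
13 | ethyl (4S)-4-[2-(acetyloxy)-4,6-dibromophenyl]-4-[5-methoxy-4-(methoxymethoxy)naphthalen-1-yl]butanoate | CC(=O)Oc1cc(Br)cc(Br)c1[C@H](c1ccc(OCOC)c2c(OC)cccc12)CCC(=O)OCC | intermediate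
14 | ethyl (4S)-4-(2,4-dibromo-6-hydroxyphenyl)-4-[5-methoxy-4-(methoxymethoxy)naphthalen-1-yl]butanoate | Oc1cc(Br)cc(Br)c1[C@H](c1ccc(OCOC)c2c(OC)cccc12)CCC(=O)OCC | intermediate (not isolated)
15 | ethyl (4S)-4-(2,4-dibromo-6-methoxyphenyl)-4-[5-methoxy-4-(methoxymethoxy)naphthalen-1-yl]butanoate | COc1cc(Br)cc(Br)c1[C@H](c1ccc(OCOC)c2c(OC)cccc12)CCC(=O)OCC | intermediate (not isolated)
16 | (4S)-4-(2,4-dibromo-6-methoxyphenyl)-4-[5-methoxy-4-(methoxymethoxy)naphthalen-1-yl]butanoic acid | COc1cc(Br)cc(Br)c1[C@H](c1ccc(OCOC)c2c(OC)cccc12)CCC(=O)O | intermediate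
17 | lithium (4S)-4-(2,4-dilithio-6-methoxyphenyl)-4-[5-methoxy-4-(methoxymethoxy)naphthalen-1-yl]butanoate | COc1cc([Li])cc([Li])c1[C@H](c1ccc(OCOC)c2c(OC)cccc12)CCC(=O)O[Li] | intermediate (not isolated)
18 | dilithium (4S)-7-lithio-5-methoxy-4-[5-methoxy-4-(methoxymethoxy)naphthalen-1-yl]-1,2,3,4-tetrahydronaphthalene-1,1-bis(olate) | COc1cc([Li])cc2c1[C@H](c1ccc(OCOC)c3c(OC)cccc13)CCC2(O[Li])O[Li] | intermediate (not isolated)
19 | (4S)-5-methoxy-4-[5-methoxy-4-(methoxymethoxy)naphthalen-1-yl]-3,4-dihydronaphthalen-1(2H)-one | COc1cccc2c1[C@H](c1ccc(OCOC)c3c(OC)cccc13)CCC2=O | intermediate (not isolated)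
20 | (4S)-4-(4-hydroxy-5-methoxynaphthalen-1-yl)-5-methoxy-3,4-dihydronaphthalen-1(2H)-one | COc1cccc2c1[C@H](c1ccc(O)c3c(OC)cccc13)CCC2=O | intermediate
21 | (1S,4S)-4-(4-hydroxy-5-methoxynaphthalen-1-yl)-5-methoxy-1,2,3,4-tetrahydronaphthalen-1-ol | COc1cccc2c1[C@H](c1ccc(O)c3c(OC)cccc13)CC[C@@H]2O | target

Total step count: 11. Longest linear sequence: 11 steps (1 to 21).

**Steps most likely to fail**

Step 7 (key step). What may go wrong: heterolysis of the C2–O bond to a dibromophenoxide and allyl cation pair (the cation being stabilised by the alkoxynaphthalene) with loss of chirality transfer, leakage through the axial-ester chair or a boat, sluggish migration to the bromine-flanked ortho carbon, or amine-promoted migration of the new C2=C3 double bond into conjugation with the two aryl groups, which would erase C4. The fallback sets out from 8 and returns at 20; in it Np stands for 5-methoxy-4-(methoxymethoxy)naphthalen-1-yl. Alcohol 8 would be acylated (picolinic acid, DCC, DMAP) to ethyl (2S,3E)-4-Np-2-[(pyridine-2-carbonyl)oxy]but-3-enoate F1. Purchasable 1-bromo-2-iodo-3-methoxybenzene would be converted by iodine–magnesium exchange (i-PrMgCl·LiCl, THF, −40 °C) into (2-bromo-6-methoxyphenyl)magnesium chloride F2. Copper-mediated allylic substitution of F1 by F2 (CuBr·SMe2, THF, −60 to −30 °C) should go anti-SN2', placing the aryl group on C4 opposite to the leaving picolinate. From the (2S)-ester this gives the same (4S) centre as the suprafacial rearrangement of the (2R)-ether, as ethyl (2E,4S)-4-(2-bromo-6-methoxyphenyl)-4-Np-but-2-enoate F3. Copper hydride reduction as in step 8 would give ethyl (4S)-4-(2-bromo-6-methoxyphenyl)-4-Np-butanoate F4, and LiOH would give (4S)-4-(2-bromo-6-methoxyphenyl)-4-Np-butanoic acid F5. With t-BuLi (3.1 equiv) under the conditions of step 10, F5 would give lithium (4S)-4-(2-lithio-6-methoxyphenyl)-4-Np-butanoate F6, which should close to dilithium (4S)-5-methoxy-4-Np-1,2,3,4-tetrahydronaphthalene-1,1-bis(olate) F7 and, after the acidic work-up, give 20 via 19. This variant needs neither the spare bromine nor steps 6 to 9, but it joins two hindered partners intermolecularly.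

Step 10. What may go wrong: slow addition of the hindered aryllithium to the lithium carboxylate, so that protonation, intermolecular acylation or attack on the solvent overtake ring closure. The fallback sets out from 16 and returns at 20 (Np as above). Acid 16 would be converted (1,1'-carbonyldiimidazole; MeNHOMe·HCl) into (4S)-4-(2,4-dibromo-6-methoxyphenyl)-N-methoxy-N-methyl-4-Np-butanamide F8. Double exchange (t-BuLi, 4.1 equiv, THF, −78 °C) would give (4S)-4-(2,4-dilithio-6-methoxyphenyl)-N-methoxy-N-methyl-4-Np-butanamide F9. This should cyclise already at −78 °C to the chelated adduct lithium (4S)-7-lithio-5-methoxy-1-[methoxy(methyl)amino]-4-Np-1,2,3,4-tetrahydronaphthalen-1-olate F10, which is stable until the acidic work-up that releases 19 and then 20.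

Step 6. What may go wrong: ionisation of the activated oxyphosphonium intermediate, which is allylic and vinylogously benzylic to the alkoxynaphthalene, giving the SN2' ether or a partly racemised SN2 ether. The fallback sets out from 5 and 9 and returns at 10. Aldehyde 5 would be methylenated (Ph3PCH3Br, KOt-Bu, THF) to 1-ethenyl-5-methoxy-4-(methoxymethoxy)naphthalene F11. Phenol 9 would be coupled under the Mitsunobu conditions with purchasable ethyl (2S)-2-hydroxybut-3-enoate, whose vinyl group gives no benzylic assistance to ionisation, to give ethyl (2R)-2-(3,5-dibromophenoxy)but-3-enoate F12. Cross-metathesis of F11 with F12 (second-generation Hoveyda–Grubbs catalyst, CH2Cl2, 40 °C) should give the (E)-alkene 10 and so also replaces steps 4 and 5.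

**Further compounds**

F1 | step 7 | ethyl (2S,3E)-4-[5-methoxy-4-(methoxymethoxy)naphthalen-1-yl]-2-[(pyridine-2-carbonyl)oxy]but-3-enoate | CCOC(=O)[C@@H](OC(=O)c1ccccn1)/C=C/c1ccc(OCOC)c2c(OC)cccc12
F2 | step 7 | (2-bromo-6-methoxyphenyl)magnesium chloride | COc1cccc(Br)c1[Mg]Cl
F3 | step 7 | ethyl (2E,4S)-4-(2-bromo-6-methoxyphenyl)-4-[5-methoxy-4-(methoxymethoxy)naphthalen-1-yl]but-2-enoate | COc1cccc(Br)c1[C@H](c1ccc(OCOC)c2c(OC)cccc12)/C=C/C(=O)OCC
F4 | step 7 | ethyl (4S)-4-(2-bromo-6-methoxyphenyl)-4-[5-methoxy-4-(methoxymethoxy)naphthalen-1-yl]butanoate | COc1cccc(Br)c1[C@H](c1ccc(OCOC)c2c(OC)cccc12)CCC(=O)OCC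
F5 | step 7 | (4S)-4-(2-bromo-6-methoxyphenyl)-4-[5-methoxy-4-(methoxymethoxy)naphthalen-1-yl]butanoic acid | COc1cccc(Br)c1[C@H](c1ccc(OCOC)c2c(OC)cccc12)CCC(=O)O
F6 | step 7 | lithium (4S)-4-(2-lithio-6-methoxyphenyl)-4-[5-methoxy-4-(methoxymethoxy)naphthalen-1-yl]butanoate | COc1cccc([Li])c1[C@H](c1ccc(OCOC)c2c(OC)cccc12)CCC(=O)O[Li]
F7 | step 7 | dilithium (4S)-5-methoxy-4-[5-methoxy-4-(methoxymethoxy)naphthalen-1-yl]-1,2,3,4-tetrahydronaphthalene-1,1-bis(olate) | COc1cccc2c1[C@H](c1ccc(OCOC)c3c(OC)cccc13)CCC2(O[Li])O[Li]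
F8 | step 10 | (4S)-4-(2,4-dibromo-6-methoxyphenyl)-N-methoxy-4-[5-methoxy-4-(methoxymethoxy)naphthalen-1-yl]-N-methylbutanamide | COc1cc(Br)cc(Br)c1[C@H](c1ccc(OCOC)c2c(OC)cccc12)CCC(=O)N(C)OC
F9 | step 10 | (4S)-4-(2,4-dilithio-6-methoxyphenyl)-N-methoxy-4-[5-methoxy-4-(methoxymethoxy)naphthalen-1-yl]-N-methylbutanamide | COc1cc([Li])cc([Li])c1[C@H](c1ccc(OCOC)c2c(OC)cccc12)CCC(=O)N(C)OC
F10 | step 10 | lithium (4S)-7-lithio-5-methoxy-1-[methoxy(methyl)amino]-4-[5-methoxy-4-(methoxymethoxy)naphthalen-1-yl]-1,2,3,4-tetrahydronaphthalen-1-olate (C1 not specified) | COc1cc([Li])cc2c1[C@H](c1ccc(OCOC)c3c(OC)cccc13)CCC2(O[Li])N(C)OC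
F11 | step 6 | 1-ethenyl-5-methoxy-4-(methoxymethoxy)naphthalene | C=Cc1ccc(OCOC)c2c(OC)cccc12
F12 | step 6 | ethyl (2R)-2-(3,5-dibromophenoxy)but-3-enoate | CCOC(=O)[C@H](Oc1cc(Br)cc(Br)c1)C=C
A1 | direct plan | 1-(benzyloxy)-4-bromo-8-methoxynaphthalene | COc1cccc2c(Br)ccc(OCc3ccccc3)c12
A2 | direct plan | 7-methoxy-2-benzofuran-1(3H)-one (7-methoxyphthalide) | COc1cccc2c1C(=O)OC2
A3 | direct plan | racemic 1-[4-(benzyloxy)-5-methoxynaphthalen-1-yl]-8-methoxy-1,4-dihydro-1,4-epoxynaphthalene, (1S,4S) and (1R,4R) | COc1cccc2c1[C@]1(c3ccc(OCc4ccccc4)c4c(OC)cccc34)O[C@H]2C=C1.COc1cccc2c1[C@@]1(c3ccc(OCc4ccccc4)c4c(OC)cccc34)O[C@@H]2C=C1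
A4 | direct plan | racemic cis-4-(4-hydroxy-5-methoxynaphthalen-1-yl)-5-methoxy-1,2,3,4-tetrahydronaphthalen-1-ol, (1S,4S) and (1R,4R) | COc1cccc2c1[C@H](c1ccc(O)c3c(OC)cccc13)CC[C@@H]2O.COc1cccc2c1[C@@H](c1ccc(O)c3c(OC)cccc13)CC[C@H]2O
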